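The numbers are invented; the flask was simulated.

The trap in west is to set the 2.2 h half-life of the activated form on the way to ring beside its 2.6 h half-life on the way to open dimer and call it a close race, since the second figure supposes the whole substrate charge present at once, and a dosed flask never holds that.

    activated form → ring (k1 = 8.8 × 10⁻⁵ s⁻¹)
    substrate + activated form → open dimer (k2 = 6.7 × 10⁻⁵ M⁻¹ s⁻¹)
    substrate + activator → activated form (k3 = 6.5 × 10⁻⁴ M⁻¹ s⁻¹)
    substrate ⇌ dormant form (K4 = 1.1, k4 = 0.0024 s⁻¹)

all flasks: substrate 1.1 M (fed, over 2.5 h); time 6.0 h
- west: activator 0.600 equiv; the fed solution adds 0.50 times the starting volume
- south: activator 1.00 equiv; the fed solution adds 0.50 times the starting volume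
- north-east: activator 1.50 equiv; the fed solution adds 0.50 times the starting volume

* share of ring in all that became ring or open dimer for west, south, north-east, in this order
* how the row runs (hardly changes / falls, then rises / falls all the way / rises, then falls / rises all the way)

- a species is counted by the substrate in it: one open dimer counts as two
- charges are per starting volume, the dose included; the dosed solution carries all of it
- "hardly changes" means that all values lie within two and a half points (for a concentration: within two and a half percent of the largest)
- run time (west): 6.0 h

Both products come from the activated form, so its concentration cancels when they are compared, and what remains is the free substrate S. An open dimer counts as two, so define C as the ring constant divided by two times the dimer constant. C is 0.657 M, the free substrate at which ring and open dimer grow equally. At any moment the ring's share is C/(C+S), and C/S is the selectivity factor.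

Two chemists argue over S. The second says that activator appears nowhere in C/(C+S). Substrate and dormant form relax with a half-life of 2.52 min, shorter than the feed of 2.5 h, so she divides the diluted charge between them and gets S of 0.349 M. That gives a share of 65.3% in every flask, and a row that hardly changes.

The first chemist answers that activator sets S. Her forecast is 78%, 84% and 90%, a row that rises all the way, on the ground that “More activator consumes the dosed substrate faster”.

My own reckoning takes her side. In west the half-life of substrate by activation, 0.45 h, holds with the activator as charged and is shorter than the feed, so as a rough first try I set the feed rate equal to activation at the charged activator. This gives S of 0.285 M in west, 0.171 M in south and 0.114 M in north-east. The shares are then 69.7%, 79.3% and 85.2%, which differ from the forecast by lying lower.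

The flasks give 78.7%, 85.2% and 90.4%, a row that rises all the way, so the flat row fails. At 2.50 h substrate stood at 31.5% of the charge in west, 24.0% in south and 17.7% in north-east. In west the dormant form held a further 33.0% at that moment, so my balance of feed against activation did not hold there. The second chemist's view keeps its ground where S lies far below C, for there the share sits near its ceiling and a further fall of S moves it little. North-east at 6.00 h is such a case: its 2.34% of the charge is S of 0.0172 M, and its share at that moment is 97.4%.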